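Count amounts first. Each exchange on E, J, L or X takes one Z and gives one D, and the one other step removes D as Q. Follow one E: it goes forward at a fork by taking a Z and back by taking a D. The charge is therefore a budget, and the mean number of exchanges per E is the equivalents (Z charged over E charged, which show whether Z can be the limiting reagent) times the fraction of Z spent.

in all of them: E 0.20 M

| run | Z | remark | time |
|---|---|---|---|
| teal | 0.18 M | run made earlier |  |
| green | 0.38 M | run made earlier |  |
| blue | 0.64 M | run made earlier |  |
| south-east | 0.600 M |  | 2.5 h |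
| north | 0.800 M |  | 2.5 h |
| north-west | 0.200 M |  | 2.5 h |

- teal (time / min: L / %, G / %): 12.0: 12.2, 0; 40.0: 7.8, 0.5; 60.0: 9.0, 0.1; 120: 11.3, 0.3
- green (time / min: L / %, G / %): 12.0: 22.2, 6.9; 40.0: 19.6, 4.0; 60.0: 22.2, 5.9; 120: 25.3, 7.5
- blue (time / min: L / %, G / %): 8.00: 28.9, 6.4; 20.0: 23.6, 11.1; 50.0: 23.3, 16.2; 120: 20.6, 28.0

(standard deviation of a reading: 1 percentage point)

- steps thought possible: E + Z <-> D + J; L + Z <-> D + X; D -> Q; X + Z <-> D + G; J + Z <-> D + L

- which of these holds the largest part of the E at the end of south-east (X / L / G / J / E)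
- which of these holds the largest part of the E at the end of north (X / L / G / J / E)
- which of these holds the largest part of the E at the end of north-west (X / L / G / J / E)
- L at the end of north, in percent of the E charged

The readings show the budget at work: teal, at 0.900 equivalents, reads G 0.3% at 120 min, and blue, at 3.20, reads G 28.0% and L 20.6% at 120 min.

| flask | equivalents |
|---|---|
| north-west | 1.00 |
| south-east | 3.00 |
| north | 4.00 |

My reckoning: north holds more Z per E than blue, so I expect G to lead there and L to stand below blue's reading. North-west's budget puts E and J ahead.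

The forecast says X for south-east, G for north, J for north-west and L 13% in north, holding that "composition is then set mainly by the Z:E ratio".

The flasks give X for south-east, G for north, J for north-west, and L 11.7% in north.

    E + Z ⇌ D + J (K = 35.0, k = 0.00810 L mol⁻¹ s⁻¹)
    L + Z ⇌ D + X (K = 1.50, k = 0.00480 L mol⁻¹ s⁻¹)
    D → Q (k = 4.00 × 10⁻⁴ s⁻¹)
    X + Z ⇌ D + G (K = 0.620, k = 0.0160 L mol⁻¹ s⁻¹)
    J + Z ⇌ D + L (K = 0.760, k = 0.0300 L mol⁻¹ s⁻¹)

North keeps 18.7% of its Z at 2.50 h, so its mean is 3.25 exchanges per E out of a budget of 4.00. Now raise Z alone to 1.4 M: that neighbour has 7.00 equiv and keeps 44.8% of its Z, so its mean is 3.87 exchanges per E. It holds G 87.6% and L 0.750%.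

All runs stem from a simulated flask on assumed constants; scatter was added.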